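## Structural features

The target, (1R,3S,4S)-3-bromo-1-[(1S,3S,5R)-3-bromo-5-hydroxy-1,2,2-trimethylcyclopentyl]-4-chloro-4-methylcyclohexan-1-ol, is a cuparane-type C15 skeleton of two carbocycles joined by the single bond C5–C1'. Ring A is a cyclopentane (C1 gem-dimethyl, C2 bromide, C3 methylene, C4 carbinol, C5 quaternary with methyl). Ring B is a cyclohexane (C1' tertiary carbinol, C2' and C3' methylenes, C4' with CH3 and Cl, C5' bromide, C6' methylene). In this numbering the stereocentres are 2S, 4R, 5S, 1'R, 4'S, 5'S; C4, C5 and C1' are contiguous across the inter-ring bond, C2 is 1,3 to C4, and C4'/C5' are vicinal and remote from C1'. On ring A the bromine, the hydroxyl and ring B lie on one face; on ring B the chlorine is cis to the C1' hydroxyl and trans to the C5' bromine. The fragile groups are the tertiary chloride, the two secondary bromides (C2 is neopentyl and prone to rearrangement) and the C4/C1' 1,3-diol, which can undergo retro-aldol cleavage when C4 is a carbonyl and fragmentation under acid. The real difficulties are the C5–C1' bond between two fully substituted stereogenic carbons, the C2 bromide, and a chlorine on the ring B face that trans-diaxial addition to a C4'=C5' alkene would not reach. The key step uses the fact that C1' bears oxygen and can be the oxygen-bearing terminus of an enol ether C1'=C6', while C5 is alpha to C4, which can be a carboxyl carbon. An ester oxygen on C5' then ties C5=C4–O and C5'–C6'=C1' into the six-atom array of a [3,3] shift that forms C5–C1' and leaves a C5'=C6' alkene in ring B.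

## Logic of the disconnections

**31 from 30.** The C4'–Cl bond is cut and the C1' oxygen is reconnected to C4' as an ether bridge. Direct bromochlorination of a C4'=C5' alkene would proceed by trans-diaxial opening in the chair that keeps the ring A substituent equatorial, which puts chlorine trans to the C1' oxygen. The bridge instead fixes the bromine on the face opposite the oxygen, and bromine participation then returns chloride to the oxygen face. Both halogen stereocentres are thereby derived from C1'. The forward step must ionise C4'–O (assisted by the anti bromine) in preference to C1'–O.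

**30 from 29.** The C4'–O and C5'–Br bonds are cut, leaving a C4'=C5' alkene and a free C1' hydroxyl. Only the bromonium ion anti to that hydroxyl can be captured across the ring at the tertiary carbon, so one alkene replaces two stereocentres. The forward step needs a boat-like closure and must outrun capture by the C4 hydroxyl at the secondary carbon.

**29 from 24 (through 28, 27 and 25).** The two O–Si bonds, the C4'–CH3 bond, the C4'–O bond of an enol sulfonate and finally the C4'=O bond are cut, back to a C4' methylene beside a C5'=C6' alkene. The rearrangement leaves its alkene at C5'=C6', and C4' is the only allylic methylene, so oxidation there is unambiguous. Conjugate reduction then moves the unsaturation to C4'=C5' on one arm only, which keeps the two arms of ring B distinct and therefore keeps C1' stereogenic. The forward steps demand oxygen substituents without weak benzylic C–H bonds, which is why silicon is used on both oxygens.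

**24 from 19 (through 22, 21 and 20).** The C2–Br bond is cut to a C2–B bond of opposite configuration, the C4–H bond to a ketone, and the C2–B bond to an enone. Displacement at the neopentyl C2 by a nucleophile is unreliable, whereas boron can be added anti to ring B and then replaced by electrophilic bromine with inversion. The forward steps require two additions from the ring A face opposite ring B (boron at C2, hydride at C4).

**19 from 16 (through 17).** The C2=C3 unsaturation is removed and the C3–C4 bond is cut, which opens ring A to a pent-4-enal. Ring A then costs one atom-economical C–H addition and one desaturation. The forward cyclisation must choose the terminal vinyl group over the ring B alkene, which stands in the same 4,5-relationship to the aldehyde.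

**16 from 14 (through 15).** Only the oxidation level of C4 changes. The forward steps must reduce a very hindered carboxylic acid without touching the allylic silyl ether.

**14 from 11.** The C5–C1' bond is cut and the ester O–C5' bond restored. The most congested bond of the target then becomes an intramolecular, suprafacial event, and 14 divides into two fragments of similar size. Re-derivation of the stereochemistry confirms that an (R)-carbinol at C5' gives (R) at C1'. The forward step demands one ketene acetal geometry paired with one transition-state topology for C5.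

**11 from 9 and 3.** The ester C–O bond is cut. 9 may be racemic because its stereocentre is erased on enolisation. The esterification must be non-acidic because 3 is an enol ether with an allylic hydroxyl.

**3 from 1 (through 2), and 9 from 4 and 5 (through 6).** 3 is traced to the symmetric diketone 1 by cutting the C5'–H bond (asymmetric reduction) and the O–Si bond. 9 is traced by cutting the bond between its alpha carbon and the quaternary carbon, a [3,3] shift of 6, and then the ester bond of 6.

## Other disconnections considered

**Alternative 1:** The cut is C1–C5 together with the C1'–O bond of a carbonate. In the forward step, bromodiethylsulfonium bromopentachloroantimonate would brominate the prenyl alkene of the dienyl tert-butyl carbonate A1, the cyclohexylidene carbon C5 would close ring A, and the carbonate would capture C1' to give A2. In its favour, one step would form ring A, quaternary C5, the C1' oxygen and the C2 bromide with its configuration. On the bromide it is better than the chosen plan, which needs three operations and an inversion at a neopentyl carbon, and it would probably be shorter through ring A. Against it, C1' in A2 carries two identical arms and is not a stereocentre, so its configuration would have to be created later by differentiating two remote, diastereotopic methylenes. The electrophile would also have to choose the trisubstituted prenyl alkene over the more electron-rich tetrasubstituted one, and a cation would have to close a five-membered ring while forming two adjacent quaternary carbons. Mechanistically it is a stepwise cationic process open to elimination and rearrangement, whereas the chosen plan makes the same congested bond by a concerted shift that sets C5 and C1' together.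

**Alternative 2:** The cut is the C5–CH3 bond. In the forward step, ZnBr2 would open the C5–O bond of the epoxy alcohol A3 while the methyl on C4 migrates, giving enone A4. In its favour, the migration is anti and stereospecific, so C5 would follow directly from the epoxide configuration. That is a more secure control element than the geometry/topology pairing of the chosen key step, and A4 already has the ring A enone oxidation pattern of 19. Against it, the Lewis acid could equally open the C1'–O bond, whose cation is not next to a carbinol carbon. A4 is also a free beta-hydroxy ketone open to retro-aldol cleavage in the basic steps that must follow, and C1' is again not stereogenic. Setting the epoxide configuration on a tetrasubstituted alkene of a tertiary allylic alcohol is a further demand. Step counts would be similar; the chosen plan keeps C1'–O silylated until C4 is an alcohol and fixes C1' early.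

**Alternative 3:** The cut is at the C2'–C3' hydrogens, with ring B arriving as an arene that is dearomatised to the quinol A5. In the forward step, a flavin-dependent ene-reductase with NADPH recycling would reduce one enone arm to give A6. In its favour, C1' would be set late under catalyst control, independently of C5, and A6 has the C4' ketone and C5'=C6' alkene of 25 without any C–H oxidation. On both points it equals or betters the chosen plan, and aryl–C5 bond formation is well developed. Against it, the enzyme would have to accept a quinol whose carbinol carbon bears a fully substituted, brominated cyclopentyl group, far from the small 4-substituents such enzymes usually tolerate. The two enone arms are diastereotopic, so enzyme and substrate bias may oppose each other. All three ring A stereocentres would have to be built with no help from ring B and carried through an oxidative dearomatisation. The chosen plan instead uses one pericyclic step for the inter-ring bond and both of its stereocentres, at the price of a longer ring B endgame.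

Key step: step 6

Remark on the chemistry: the oxygen on C1' is carried as a tert-butyldimethylsilyl ether rather than a benzylic ether because a benzylic C–H bond would compete in the radical allylic oxidation of step 15. The skeleton and configurations of the key-step precursor 11 and product 14 are otherwise unchanged.

## Route

Step 1
Reactants: 1 cyclohexane-1,3-dione
Product: 2 3-(tert-butyldimethylsilyloxy)cyclohex-2-en-1-one
Conditions: t-BuMe2SiCl, Et3N, CH2Cl2, 0 → 23 °C; non-aqueous work-up
Reagents that add atoms: tert-butyldimethylsilyl chloride, CC(C)(C)[Si](C)(C)Cl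
Why: O-silylation of the enol of a 1,3-diketone gives the vinylogous silyl ester; the silyloxy group is still a donor for the later [3,3] shift but has no weak C–H bond and stabilises an allyl cation less than an alkyl enol ether.

Step 2
Reactants: 2 3-(tert-butyldimethylsilyloxy)cyclohex-2-en-1-one
Product: 3 (R)-3-(tert-butyldimethylsilyloxy)cyclohex-2-en-1-ol
Conditions: (S)-1-methyl-3,3-diphenyltetrahydro-1H,3H-pyrrolo[1,2-c][1,3,2]oxazaborole ((S)-Me-CBS, 20 mol %), catecholborane, toluene, −78 → −40 °C; MeOH, then 1 M NaOH wash; used without acidic chromatography
Reagents that add atoms: none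
Why: CBS reduction of an enone, with the alkenyl flank as the large group and the ring CH2 as the small one, so the (S)-catalyst should give the (R)-carbinol; a basic work-up avoids the acid-induced loss of the allylic hydroxyl typical of 3-oxygenated cyclohexenols.

Step 3
Reactants: 4 prenol (3-methylbut-2-en-1-ol); 5 propionyl chloride
Product: 6 prenyl propionate
Conditions: Et3N, 4-(dimethylamino)pyridine (cat.), CH2Cl2, 0 °C
Reagents that add atoms: none
Why: Routine acylation of a primary allylic alcohol by an acid chloride.

Step 4
Reactants: 6 prenyl propionate
Product: 9 rac-2,3,3-trimethylpent-4-enoic acid, via silyl ketene acetal 7 (not isolated), via trimethylsilyl ester 8 (not isolated)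
Conditions: LiN(iPr)2, THF, −78 °C; Me3SiCl, −78 → 23 °C, then 65 °C; 1 M NaOH, then HCl to pH 2
Reagents that add atoms: none
Why: Ireland–Claisen rearrangement; the [3,3] shift forms the bond from the alpha carbon to the dimethyl-substituted allyl terminus, creating the quaternary carbon that becomes C1 and the vinyl group that becomes C2/C3. The new stereocentre is left racemic because it is erased in step 6.

Step 5
Reactants: 9 rac-2,3,3-trimethylpent-4-enoic acid; 3 (R)-3-(tert-butyldimethylsilyloxy)cyclohex-2-en-1-ol
Product: 11 (1R)-3-(tert-butyldimethylsilyloxy)cyclohex-2-en-1-yl (2RS)-2,3,3-trimethylpent-4-enoate, via acyl chloride 10 (not isolated)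
Conditions: (COCl)2, N,N-dimethylformamide (cat.), CH2Cl2, 0 → 23 °C, evaporate; then 3, Et3N, 4-(dimethylamino)pyridine (cat.), CH2Cl2, −20 → 0 °C; NaHCO3 work-up, Et3N-deactivated silica
Reagents that add atoms: none
Why: Acylation through the acid chloride under basic conditions joins the hindered acid to the acid-sensitive alcohol without touching C5', so the (R) configuration is kept; both alpha-epimers are carried on.

Step 6
Reactants: 11 (1R)-3-(tert-butyldimethylsilyloxy)cyclohex-2-en-1-yl (2RS)-2,3,3-trimethylpent-4-enoate
Product: 14 (2R)-2-[(1R)-1-(tert-butyldimethylsilyloxy)cyclohex-2-en-1-yl]-2,3,3-trimethylpent-4-enoic acid, via silyl ketene acetal 12 (not isolated), via trimethylsilyl ester 13 (not isolated)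
Conditions: LiN(iPr)2, THF, −78 °C; Me3SiCl/Et3N, −78 → 23 °C, then 45 °C; 1 M NaOH, then NaH2PO4 to pH 4–5
Reagents that add atoms: none
Why: Deprotonation of 11 by the lithium amide in THF alone goes through a closed transition state in which the tert-alkyl group (future C1) avoids the amide and ends cis to the allylic oxygen, with methyl cis to O–Li; silylation fixes this as 12, and both alpha-epimers converge. 12 then rearranges through the chair array C5=C4–O–C5'–C6'=C1': the O–C5' bond breaks, C5–C1' forms and the alkene moves to C5'=C6'; no ring closes. The closest known reaction type is the Ireland–Claisen rearrangement of esters of 3-oxygenated cyclic allylic alcohols (glycal esters), which bond at the oxygen-bearing alkene terminus, and of alpha,alpha-disubstituted esters, which give adjacent fully substituted carbons. C1' is controlled by the C5' carbinol: the new bond forms on the ring face from which the ester oxygen leaves, so (R)-C5' becomes (R)-C1'. C5 is controlled by the pairing of this ketene acetal geometry with the chair, in which the tert-alkyl group sits on the outer axial position and methyl is equatorial. The boat open to the same geometry would force the tert-alkyl group over the ring B methylenes, whereas the chair costs only a contact between OSiMe3 and the ring, which is why the smallest silyl group is used. The step must also favour the [3,3] shift over ionisation of the allylic C–O bond; the silyloxy donor on the terminus lowers the barrier of the shift, and low temperature, an ether solvent and amine buffering hold back ionisation. Mild hydrolysis of 13 gives 14.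

Step 7
Reactants: 14 (2R)-2-[(1R)-1-(tert-butyldimethylsilyloxy)cyclohex-2-en-1-yl]-2,3,3-trimethylpent-4-enoic acid
Product: 15 primary alcohol 2-[(1R)-1-(tert-butyldimethylsilyloxy)cyclohex-2-en-1-yl]-2,3,3-trimethylpent-4-en-1-ol (quaternary carbon as in 14)
Conditions: LiAlH4, THF, 0 → 65 °C; H2O/NaOH work-up
Reagents that add atoms: none
Why: Hydride reduction of a hindered carboxylic acid needs heat but touches neither the alkenes nor the tertiary silyl ether; no stereocentre is involved.

Step 8
Reactants: 15 primary alcohol
Product: 16 aldehyde 2-[(1R)-1-(tert-butyldimethylsilyloxy)cyclohex-2-en-1-yl]-2,3,3-trimethylpent-4-enal (quaternary carbon as in 14)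
Conditions: Dess–Martin periodinane, NaHCO3, CH2Cl2, 0 → 23 °C
Reagents that add atoms: none
Why: Buffered Dess–Martin oxidation of a neopentyl alcohol; the aldehyde has no alpha hydrogen and cannot epimerise or enolise.

Step 9
Reactants: 16 aldehyde
Product: 17 cyclopentanone 2-[(1R)-1-(tert-butyldimethylsilyloxy)cyclohex-2-en-1-yl]-2,3,3-trimethylcyclopentan-1-one (C5 as in 14)
Conditions: [Rh(Ph2PCH2CH2PPh2)]BF4 (5 mol %, from its norbornadiene complex and H2), CH2Cl2, 23 °C
Reagents that add atoms: none
Why: Intramolecular hydroacylation of a pent-4-enal by cationic monovalent rhodium: the metal inserts into the aldehyde C–H bond, the vinyl group inserts, and reductive elimination forms C3–C4 and closes ring A. The terminal monosubstituted alkene should react far faster than the cyclic disubstituted ring B alkene, whose closure would give a strained bridged ketone, and the four substituents on the chain favour cyclisation over decarbonylation.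

Step 10
Reactants: 17 cyclopentanone
Product: 19 enone 5-[(1R)-1-(tert-butyldimethylsilyloxy)cyclohex-2-en-1-yl]-4,4,5-trimethylcyclopent-2-en-1-one (C5 as in 14), via silyl enol ether 18 (not isolated)
Conditions: LiN(iPr)2, Me3SiCl, THF, −78 °C; then Pd(OAc)2 (1.1 equiv), MeCN, 23 °C
Reagents that add atoms: none
Why: Saegusa–Ito desaturation; C3 is the only enolisable position, so the silyl enol ether and the C2=C3 double bond form regiospecifically under divalent palladium.

Step 11
Reactants: 19 enone
Product: 20 boryl ketone 2-[(1R)-1-(tert-butyldimethylsilyloxy)cyclohex-2-en-1-yl]-2,3,3-trimethyl-4-(4,4,5,5-tetramethyl-1,3,2-dioxaborolan-2-yl)cyclopentan-1-one (boron on C2 trans to ring B)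
Conditions: bis(pinacolato)diboron, CuCl (5 mol %), NaOt-Bu (10 mol %), bis[2-(diphenylphosphino)phenyl] ether (5 mol %), MeOH (2 equiv), THF, 0 → 23 °C
Reagents that add atoms: bis(pinacolato)diboron, CC1(C)OB(B2OC(C)(C)C(C)(C)O2)OC1(C)C
Why: Conjugate borylation of a cyclic enone by a monovalent copper boryl species. C2 should be attacked on the face opposite the bulky ring B substituent on C5, so boron ends trans to ring B, and methanol protonates the copper enolate.

Step 12
Reactants: 20 boryl ketone
Product: 21 hydroxy boronate (C4–OH cis to ring B and trans to the C2 boron)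
Conditions: NaBH4, MeOH–THF, −40 → 0 °C
Reagents that add atoms: none
Why: Borohydride reduction of a cyclopentanone with an alpha quaternary centre; hydride should come from the methyl face of C5, away from ring B, so the hydroxyl ends cis to ring B as in the target.

Step 13
Reactants: 21 hydroxy boronate
Product: 22 triethylsilyl ether of 21
Conditions: Et3SiOSO2CF3, 2,6-lutidine, CH2Cl2, −78 → 0 °C
Reagents that add atoms: triethylsilyl trifluoromethanesulfonate, CC[Si](CC)(CC)OS(=O)(=O)C(F)(F)F
Why: Silyl triflate silylation of a hindered secondary alcohol; the ether protects C4–O against the aryllithium, the oxidant and the hydride of steps 14–16.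

Step 14
Reactants: 22 triethylsilyl ether of 21
Product: 24 bromide (C2–Br cis to ring B and to C4–OSiEt3), via boronate complex 23 (not isolated)
Conditions: 3,5-(CF3)2C6H3Li (from the aryl bromide and n-BuLi), THF, −78 °C; then N-bromosuccinimide, THF, −78 → 0 °C
Reagents that add atoms: N-bromosuccinimide, BrN1C(=O)CCC1=O
Why: Stereoinvertive electrophilic bromination of a secondary boronic ester: the aryllithium forms a tetracoordinate boronate whose C–B bond attacks bromine through the lobe opposite boron. The bromine therefore enters on the ring B face with inversion and without a carbocation that could rearrange at the neopentyl carbon.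

Step 15
Reactants: 24 bromide
Product: 25 ring B enone (C4'=O conjugated with C5'=C6')
Conditions: Rh2(caprolactamate)4 (1 mol %), t-BuOOH (5 equiv), K2CO3, CH2Cl2, 23 °C
Reagents that add atoms: tert-butyl hydroperoxide, CC(C)(C)OO
Why: Radical allylic C–H oxidation of a cyclohexene to the enone; C4' is the only allylic CH2, and trapping of the allyl radical at C6' is disfavoured by the adjacent quaternary C1'. The molecule now has no benzylic ether to compete.

Step 16
Reactants: 25 ring B enone
Product: 27 enol triflate (C4'(OSO2CF3)=C5'), via lithium enolate 26 (not isolated)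
Conditions: LiBH(s-Bu)3, THF, −78 °C; then PhN(SO2CF3)2, −78 → 0 °C
Reagents that add atoms: N-phenylbis(trifluoromethanesulfonimide), O=S(=O)(N(c1ccccc1)S(=O)(=O)C(F)(F)F)C(F)(F)F
Why: Conjugate hydride addition to a beta-unsubstituted cyclohexenone gives the C4'–C5' enolate regiospecifically, and O-triflation fixes it. The double bond therefore lies on the C5' arm only, which keeps the two arms of ring B distinct and C1' stereogenic.

Step 17
Reactants: 27 enol triflate
Product: 28 methyl alkene (C4'(CH3)=C5')
Conditions: MeZnCl, Pd(PPh3)4 (5 mol %), THF, 23 → 50 °C
Reagents that add atoms: methylzinc chloride, C[Zn]Cl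
Why: Negishi coupling; zerovalent palladium with triarylphosphine ligands inserts into the alkenyl C–O bond of the triflate much faster than into a hindered secondary alkyl C–Br bond, and the methylzinc reagent does not attack the bromide or the silyl ethers.

Step 18
Reactants: 28 methyl alkene
Product: 29 diol (free C4–OH and C1'–OH)
Conditions: 48% aq. HF, MeCN, 0 → 23 °C
Reagents that add atoms: none
Why: Acidic fluoride cleaves both silyl ethers without the basicity that could eliminate the C2 bromide; C1' is by now only homoallylic and not prone to ionise.

Step 19
Reactants: 29 diol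
Product: 30 bromoether (7-oxabicyclo[2.2.1]heptane with O bridging C1' and C4' and C5'–Br on the face opposite the bridge)
Conditions: N-bromosuccinimide, NaHCO3, CH2Cl2, −20 → 0 °C, dark
Reagents that add atoms: N-bromosuccinimide, BrN1C(=O)CCC1=O
Why: Bromoetherification of a 4-methylcyclohex-3-enol. Bromonium formation is reversible, and only the ion anti to the C1' hydroxyl can be opened across the ring at the tertiary C4', so C5'–Br is set trans to the C1' oxygen; capture by the C4 hydroxyl would have to occur at the secondary carbon and is electronically disfavoured.

Step 20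
Reactants: 30 bromoether
Product: 31 (1R,3S,4S)-3-bromo-1-[(1S,3S,5R)-3-bromo-5-hydroxy-1,2,2-trimethylcyclopentyl]-4-chloro-4-methylcyclohexan-1-ol
Conditions: TiCl4, CH2Cl2, −78 → −40 °C; sat. aq. NaHCO3 at −78 °C
Reagents that add atoms: titanium tetrachloride, Cl[Ti](Cl)(Cl)Cl
Why: Lewis acid cleavage of a tertiary bridging ether. Coordination of titanium to the ether oxygen lets the anti C5' bromine push out the C4'–O bond, the reverse of step 19, and chloride opens the bromonium ion at the tertiary carbon from the oxygen face. The result is net retention at C4' (Cl cis to the C1' hydroxyl, trans to Br), and the C1' hydroxyl is released on work-up.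

## Compound list

1 | cyclohexane-1,3-dione | O=C1CCCC(=O)C1 | starting material
2 | 3-(tert-butyldimethylsilyloxy)cyclohex-2-en-1-one | O=C1CCCC(O[Si](C)(C)C(C)(C)C)=C1 | intermediate
3 | (R)-3-(tert-butyldimethylsilyloxy)cyclohex-2-en-1-ol | O[C@@H]1CCCC(O[Si](C)(C)C(C)(C)C)=C1 | intermediate
4 | prenol (3-methylbut-2-en-1-ol) | CC(C)=CCO | starting material
5 | propionyl chloride | CCC(Cl)=O | starting material
6 | prenyl propionate | CCC(=O)OCC=C(C)C | intermediate
7 | trimethylsilyl ketene acetal of 6 | C/C=C(\OCC=C(C)C)O[Si](C)(C)C | intermediate
8 | trimethylsilyl 2,3,3-trimethylpent-4-enoate | C=CC(C)(C)C(C)C(=O)O[Si](C)(C)C | intermediate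
9 | rac-2,3,3-trimethylpent-4-enoic acid | C=CC(C)(C)C(C)C(=O)O | intermediate
10 | 2,3,3-trimethylpent-4-enoyl chloride | C=CC(C)(C)C(C)C(Cl)=O | intermediate
11 | (1R)-3-(tert-butyldimethylsilyloxy)cyclohex-2-en-1-yl (2RS)-2,3,3-trimethylpent-4-enoate | C=CC(C)(C)C(C)C(=O)O[C@@H]1CCCC(O[Si](C)(C)C(C)(C)C)=C1 | intermediate
12 | trimethylsilyl ketene acetal of 11 (tert-alkyl group cis to the allylic oxygen) | C=CC(C)(C)/C(C)=C(\O[C@@H]1CCCC(O[Si](C)(C)C(C)(C)C)=C1)O[Si](C)(C)C | intermediate
13 | trimethylsilyl ester of 14 | C[Si](C)(C)OC(=O)[C@@](C(C)(C)C=C)(C)[C@@]1(O[Si](C)(C)C(C)(C)C)CCCC=C1 | intermediate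
14 | (2R)-2-[(1R)-1-(tert-butyldimethylsilyloxy)cyclohex-2-en-1-yl]-2,3,3-trimethylpent-4-enoic acid | OC(=O)[C@@](C(C)(C)C=C)(C)[C@@]1(O[Si](C)(C)C(C)(C)C)CCCC=C1 | intermediate
15 | primary alcohol from 14 | OC[C@@](C(C)(C)C=C)(C)[C@@]1(O[Si](C)(C)C(C)(C)C)CCCC=C1 | intermediate
16 | aldehyde from 15 | O=C[C@@](C(C)(C)C=C)(C)[C@@]1(O[Si](C)(C)C(C)(C)C)CCCC=C1 | intermediate
17 | ring A cyclopentanone | CC1(C)CCC(=O)[C@@]1(C)[C@@]1(O[Si](C)(C)C(C)(C)C)CCCC=C1 | intermediate
18 | trimethylsilyl enol ether of 17 | CC1(C)CC=C(O[Si](C)(C)C)[C@@]1(C)[C@@]1(O[Si](C)(C)C(C)(C)C)CCCC=C1 | intermediate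
19 | ring A enone | CC1(C)C=CC(=O)[C@@]1(C)[C@@]1(O[Si](C)(C)C(C)(C)C)CCCC=C1 | intermediate
20 | C2 pinacolboryl ketone (boron trans to ring B) | CC1(C)[C@H](B2OC(C)(C)C(C)(C)O2)CC(=O)[C@@]1(C)[C@@]1(O[Si](C)(C)C(C)(C)C)CCCC=C1 | intermediate
21 | hydroxy boronate (C4–OH cis to ring B) | CC1(C)[C@H](B2OC(C)(C)C(C)(C)O2)C[C@@H](O)[C@@]1(C)[C@@]1(O[Si](C)(C)C(C)(C)C)CCCC=C1 | intermediate
22 | triethylsilyl ether of 21 | CC1(C)[C@H](B2OC(C)(C)C(C)(C)O2)C[C@@H](O[Si](CC)(CC)CC)[C@@]1(C)[C@@]1(O[Si](C)(C)C(C)(C)C)CCCC=C1 | intermediate
23 | lithium aryl boronate complex of 22 | [Li+].CC1(C)[C@H]([B-]2(c3cc(C(F)(F)F)cc(C(F)(F)F)c3)OC(C)(C)C(C)(C)O2)C[C@@H](O[Si](CC)(CC)CC)[C@@]1(C)[C@@]1(O[Si](C)(C)C(C)(C)C)CCCC=C1 | intermediate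
24 | C2 bromide (Br cis to ring B) | CC1(C)[C@@H](Br)C[C@@H](O[Si](CC)(CC)CC)[C@@]1(C)[C@@]1(O[Si](C)(C)C(C)(C)C)CCCC=C1 | intermediate
25 | ring B enone (C4'=O, C5'=C6') | CC1(C)[C@@H](Br)C[C@@H](O[Si](CC)(CC)CC)[C@@]1(C)[C@@]1(O[Si](C)(C)C(C)(C)C)CCC(=O)C=C1 | intermediate
26 | lithium enolate (C4'(OLi)=C5') | CC1(C)[C@@H](Br)C[C@@H](O[Si](CC)(CC)CC)[C@@]1(C)[C@@]1(O[Si](C)(C)C(C)(C)C)CCC(O[Li])=CC1 | intermediate
27 | enol triflate (C4'(OTf)=C5') | CC1(C)[C@@H](Br)C[C@@H](O[Si](CC)(CC)CC)[C@@]1(C)[C@@]1(O[Si](C)(C)C(C)(C)C)CCC(OS(=O)(=O)C(F)(F)F)=CC1 | intermediate
28 | methyl alkene (C4'(CH3)=C5') | CC1(C)[C@@H](Br)C[C@@H](O[Si](CC)(CC)CC)[C@@]1(C)[C@@]1(O[Si](C)(C)C(C)(C)C)CCC(C)=CC1 | intermediate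
29 | diol (C4–OH, C1'–OH) | CC1(C)[C@@H](Br)C[C@@H](O)[C@@]1(C)[C@@]1(O)CCC(C)=CC1 | intermediate
30 | bromoether (O bridge C1'–C4', C5'–Br anti to the bridge) | CC1(C)[C@@H](Br)C[C@@H](O)[C@@]1(C)[C@]12CC[C@](C)(O1)[C@@H](Br)C2 | intermediate
31 | (1R,3S,4S)-3-bromo-1-[(1S,3S,5R)-3-bromo-5-hydroxy-1,2,2-trimethylcyclopentyl]-4-chloro-4-methylcyclohexan-1-ol | CC1(C)[C@@H](Br)C[C@@H](O)[C@@]1(C)[C@@]1(O)CC[C@](C)(Cl)[C@@H](Br)C1 | target

## Step count and least certain steps

Total: 20 steps. Longest linear sequence: 18 steps (steps 1, 2 and 5–20; the branch through steps 3 and 4 is equally long).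

**Step 6 (key step).** The hindered alpha C–H may be removed slowly or with incomplete geometric control, the boat may compete with the chair, or the allylic ester may ionise and eliminate before the shift. Each of these would erode the C5 configuration or cost material. Fallback: set out from 10 and 3 and make the enolate without deprotonation. Et3N converts 10 into methyl(2-methylbut-3-en-2-yl)ketene F1. The lithium alkoxide of 3, lithium (R)-3-(tert-butyldimethylsilyloxy)cyclohex-2-en-1-olate F2 (n-BuLi, THF, −78 °C, kept cold to prevent silyl migration), adds to F1 from the methyl side to give the lithium ester enolate F3 with methyl cis to the allylic oxygen. Trapping with t-BuMe2SiCl in the presence of N,N'-dimethylpropyleneurea gives the tert-butyldimethylsilyl ketene acetal F4. This is the complementary geometry, which leads to the same C5 configuration through the boat; the bulky silyl group disfavours the chair. Rearrangement gives the tert-butyldimethylsilyl ester F5, and hydrolysis (K2CO3, MeOH–H2O) returns to 14.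

**Step 20.** Ionisation of the C1'–O bond, next to quaternary C5, may compete with the bromine-assisted ionisation of C4'–O. With a titanium alkoxide on C4 this could trigger cleavage of the C4–C5 bond or a skeletal shift. Fallback: set out from 29 and acetylate the secondary hydroxyl (Ac2O, pyridine, 4-(dimethylamino)pyridine) to the C4 acetate of 29 F6, so that the C4 oxygen is neither a fragmentation donor nor a competing nucleophile. N-Bromosuccinimide then gives the C4 acetate of 30 F7, TiCl4 gives the C4 acetate of 31 F8, and K2CO3 in MeOH returns to 31.

**Step 14.** Bromine must approach C2 on the ring B face, next to the gem-dimethyl carbon. If the polar pathway is slow, single-electron transfer would give a radical and loss of stereospecificity. Fallback: set out from 22 and oxidise the C–B bond with retention (NaBO3·4H2O, THF–H2O) to the C2 alcohol F9, with hydroxyl trans to ring B. Tf2O and pyridine convert it into the C2 triflate F10, and Bu4NBr in toluene displaces with inversion to return to 24. This fallback carries its own risk of methyl migration at the neopentyl carbon.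

**Step 9.** The acyl rhodium hydride of this very hindered aldehyde may decarbonylate, or the ring B alkene may insert instead of the vinyl group. Fallback: set out from 16 and add vinylmagnesium bromide to give the divinyl carbinol F11. Ring-closing metathesis with the second-generation Grubbs catalyst RuCl2(=CHPh)(PCy3)(H2IMes), to which the cyclohexene is inert, gives the cyclopent-2-en-1-ol F12, and MnO2 oxidation returns to 19, one step later than the main route.

**Step 2.** The vinylogous silyl ester is a weak electrophile, so reduction may be slow and poorly enantioselective, and the product may lose its allylic hydroxyl on work-up. Fallback: set out from 2 and reduce with i-Bu2AlH (toluene, −78 °C, basic work-up) to rac-3-(tert-butyldimethylsilyloxy)cyclohex-2-en-1-ol F13. Immobilised Candida antarctica lipase B with vinyl acetate should acylate the (R)-enantiomer to the (R)-acetate F14, which is separated from the unreacted (S)-alcohol and methanolysed (K2CO3, MeOH) to return to 3.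

## Further compounds

F1 | step 6 | methyl(2-methylbut-3-en-2-yl)ketene | C=CC(C)(C)C(C)=C=O
F2 | step 6 | lithium (R)-3-(tert-butyldimethylsilyloxy)cyclohex-2-en-1-olate | [Li]O[C@@H]1CCCC(O[Si](C)(C)C(C)(C)C)=C1
F3 | step 6 | lithium ester enolate (methyl cis to the allylic oxygen) | C=CC(C)(C)/C(C)=C(/O[C@@H]1CCCC(O[Si](C)(C)C(C)(C)C)=C1)O[Li]
F4 | step 6 | tert-butyldimethylsilyl ketene acetal (methyl cis to the allylic oxygen) | C=CC(C)(C)/C(C)=C(/O[C@@H]1CCCC(O[Si](C)(C)C(C)(C)C)=C1)O[Si](C)(C)C(C)(C)C
F5 | step 6 | tert-butyldimethylsilyl ester of 14 | CC(C)(C)[Si](C)(C)OC(=O)[C@@](C(C)(C)C=C)(C)[C@@]1(O[Si](C)(C)C(C)(C)C)CCCC=C1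
F6 | step 20 | C4 acetate of 29 | CC1(C)[C@@H](Br)C[C@@H](OC(C)=O)[C@@]1(C)[C@@]1(O)CCC(C)=CC1
F7 | step 20 | C4 acetate of 30 | CC1(C)[C@@H](Br)C[C@@H](OC(C)=O)[C@@]1(C)[C@]12CC[C@](C)(O1)[C@@H](Br)C2
F8 | step 20 | C4 acetate of 31 | CC1(C)[C@@H](Br)C[C@@H](OC(C)=O)[C@@]1(C)[C@@]1(O)CC[C@](C)(Cl)[C@@H](Br)C1
F9 | step 14 | C2 alcohol (hydroxyl trans to ring B) | CC1(C)[C@H](O)C[C@@H](O[Si](CC)(CC)CC)[C@@]1(C)[C@@]1(O[Si](C)(C)C(C)(C)C)CCCC=C1
F10 | step 14 | C2 triflate | CC1(C)[C@H](OS(=O)(=O)C(F)(F)F)C[C@@H](O[Si](CC)(CC)CC)[C@@]1(C)[C@@]1(O[Si](C)(C)C(C)(C)C)CCCC=C1
F11 | step 9 | divinyl carbinol from 16 (carbinol epimers) | C=CC(O)[C@@](C(C)(C)C=C)(C)[C@@]1(O[Si](C)(C)C(C)(C)C)CCCC=C1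
F12 | step 9 | cyclopent-2-en-1-ol (carbinol epimers) | CC1(C)C=CC(O)[C@@]1(C)[C@@]1(O[Si](C)(C)C(C)(C)C)CCCC=C1
F13 | step 2 | rac-3-(tert-butyldimethylsilyloxy)cyclohex-2-en-1-ol | OC1CCCC(O[Si](C)(C)C(C)(C)C)=C1
F14 | step 2 | (R)-3-(tert-butyldimethylsilyloxy)cyclohex-2-en-1-yl acetate | CC(=O)O[C@@H]1CCCC(O[Si](C)(C)C(C)(C)C)=C1
A1 | alternative 1 | tert-butyl [(3R)-2-(1,4-dioxaspiro[4.5]decan-8-ylidene)-6-methylhept-5-en-3-yl] carbonate | CC(C)=CC[C@@H](OC(=O)OC(C)(C)C)C(C)=C1CCC2(CC1)OCCO2
A2 | alternative 1 | ring A bromide with C4–O and C1'–O as cyclic carbonate, ring B as ethylene ketal | CC1(C)[C@@H](Br)C[C@H]2OC(=O)OC3(CCC4(CC3)OCCO4)[C@@]12C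
A3 | alternative 2 | spiro-epoxy alcohol (epoxide across C5–C1', tertiary carbinol at C4, ring B as ethylene ketal) | CC1(C)C=C[C@@](C)(O)[C@@]12OC23CCC4(CC3)OCCO4
A4 | alternative 2 | 5-(1-hydroxycyclohexyl ketal)-4,4,5-trimethylcyclopent-2-enone | CC1(C)C=CC(=O)[C@@]1(C)C1(O)CCC2(CC1)OCCO2
A5 | alternative 3 | 4-hydroxycyclohexa-2,5-dienone bearing the complete ring A at C1' | CC1(C)[C@@H](Br)C[C@@H](O)[C@@]1(C)C1(O)C=CC(=O)C=C1
A6 | alternative 3 | 4-hydroxycyclohex-2-enone with C1' defined | CC1(C)[C@@H](Br)C[C@@H](O)[C@@]1(C)[C@@]1(O)CCC(=O)C=C1
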